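**Retrosynthetic overview**
- The route rests on the substitution pattern of the single benzene ring. The oxygens on C2 and C4 with the C3–H between them, together with C5, are the four carbons of a 1,1,3-trioxygenated buta-1,3-diene. C1 (hydroxyl) and C6 (heneicosyl) are the two alkyne carbons of an acetyl alkyne.
- C1–OH is traced back to C1–OAc and then to C1–C(O)CH3 (Baeyer–Villiger oxidation with aryl migration). The C2 methyl ether is traced back to a hydrogen-bonded C2 phenol.
- The only ring is formed in one step: Diels–Alder cycloaddition of 1,3-dimethoxy-1-(trimethylsilyloxy)buta-1,3-diene with pentacos-3-yn-2-one makes C1–C2 and C5–C6, and loss of methanol with desilylation aromatises the adduct.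
- The diene comes from methyl acetoacetate (enol ether, γ-deprotonation, O-silylation). The ynone comes from 1-docosanol (oxidation, one-carbon alkynylation, acetylation of the acetylide).

Key step: step 6

Assumption: in the acidic aromatisation of the cycloadduct the ketal carbon is taken to lose methanol and keep the oxygen that carried silicon, giving the hydrogen-bonded phenol. Loss of the silyloxy group instead would give the dimethoxy ketone of step 7 directly, so both modes converge.

**Route**

Step 1
Reactants: 1 methyl acetoacetate; 2 trimethyl orthoformate
Product: 4 methyl (E)-3-methoxybut-2-enoate, via methyl 3,3-dimethoxybutanoate 3 (not isolated)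
Conditions: H2SO4 (cat.), neat, rt; then quinoline, distillation
Reagents that add atoms: none
Why: Acid-catalysed ketalisation of the ketone by the orthoformate and loss of methanol on distillation is the standard enol ether synthesis from a β-keto ester; the conjugated (E)-isomer should predominate and its geometry has no later consequence.

Step 2
Reactants: 4 methyl (E)-3-methoxybut-2-enoate
Product: 6 1,3-dimethoxy-1-(trimethylsilyloxy)buta-1,3-diene, via lithium dienolate 5 (not isolated)
Conditions: LiN(i-Pr)2, THF, −78 °C; then Me3SiCl, −78 °C → rt; pentane, filtration, distillation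
Reagents that add atoms: chlorotrimethylsilane, C[Si](C)(C)Cl
Why: Kinetic γ-deprotonation of the vinylogous ester gives the extended dienolate, which the silyl chloride should trap on oxygen (O-silylation of an ester enolate to a silyl ketene acetal).

Step 3
Reactants: 7 1-docosanol
Product: 8 docosanal
Conditions: TEMPO (cat.), PhI(OAc)2, CH2Cl2, 35 °C
Reagents that add atoms: none
Why: Oxoammonium-mediated oxidation of a primary alcohol in a non-aqueous medium should stop at the aldehyde, and the gentle warming needed to dissolve the waxy alcohol is tolerated.

Step 4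
Reactants: 8 docosanal
Product: 9 tricos-1-yne
Conditions: dimethyl (1-diazo-2-oxopropyl)phosphonate, K2CO3, MeOH/THF, rt
Reagents that add atoms: dimethyl (1-diazo-2-oxopropyl)phosphonate, COP(=O)(OC)C(=[N+]=[N-])C(C)=O
Why: Ohira–Bestmann alkynylation: methanolysis of the acetyl group releases the diazomethylphosphonate anion, which olefinates the aldehyde, and loss of N2 with a 1,2-hydride shift gives the terminal alkyne with one added carbon.

Step 5
Reactants: 9 tricos-1-yne; 10 N-methoxy-N-methylacetamide
Product: 13 pentacos-3-yn-2-one, via lithium tricos-1-yn-1-ide 11 (not isolated), via lithium hemiaminal alkoxide 12 (not isolated)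
Conditions: n-BuLi, THF, −40 → 0 °C; then 10, −40 °C → rt; then 1 M HCl, 0 °C
Reagents that add atoms: none
Why: Acylation of a lithium acetylide by an N-methoxy-N-methyl amide; the chelated tetrahedral adduct should persist until the acidic quench, so no second addition to the ynone occurs.

Step 6
Reactants: 6 1,3-dimethoxy-1-(trimethylsilyloxy)buta-1,3-diene; 13 pentacos-3-yn-2-one
Product: 15 1-(2-heneicosyl-6-hydroxy-4-methoxyphenyl)ethan-1-one, via cyclohexa-1,4-diene cycloadduct 14 (not isolated)
Conditions: 6 (2.5 equiv), PhMe, 100 °C, sealed tube, Ar; then 1 M HCl, THF, rt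
Reagents that add atoms: none
Why: A thermal, normal-electron-demand Diels–Alder cycloaddition, asynchronous in its bond formation: the CH2 terminus of the electron-rich diene 6 bonds in advance to the chain-bearing β-carbon of ynone 13 and the ketene-acetal carbon closes onto the acetyl-bearing α-carbon, giving cyclohexa-1,4-diene 14. The closest known reaction type is the cycloaddition of 1,1,3-trioxygenated buta-1,3-dienes to acetylenic ketones and esters, followed by aromatising elimination to resorcinol derivatives. The one ring of the target is closed by this intermolecular (4+2) cycloaddition, which forms both new ring bonds (target C1–C2 and C5–C6); aqueous acid then cleaves the O–Si bond of the mixed ketal, methanol is expelled and the ring CH2 loses a proton, so that the carbocycle becomes the benzene ring. No stereocentre has to be controlled, because the ketal carbon of 14, formed as a racemate, ends as an sp2 ring carbon; for the same reason either geometry of the ketene acetal of 6 can be used. The selectivity required is regiochemical, and the matched polarisation of the partners secures it: the largest HOMO coefficient of 6 lies on the CH2 terminus, which receives electron density from the 3-methoxy group and the ketene-acetal oxygens, and the largest LUMO coefficient of 13 lies on the β-carbon. The hydroxyl that emerges next to the acetyl group is hydrogen-bonded to its carbonyl, which should favour loss of methanol over loss of the silyloxy group.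

Step 7
Reactants: 15 1-(2-heneicosyl-6-hydroxy-4-methoxyphenyl)ethan-1-one
Product: 16 1-(2-heneicosyl-4,6-dimethoxyphenyl)ethan-1-one
Conditions: MeI, K2CO3, acetone, reflux
Reagents that add atoms: iodomethane, CI
Why: Williamson O-methylation; carbonate in refluxing acetone should deprotonate the chelated phenol, while the methyl ketone is not enolised under these conditions.

Step 8
Reactants: 16 1-(2-heneicosyl-4,6-dimethoxyphenyl)ethan-1-one
Product: 17 2-heneicosyl-4,6-dimethoxyphenyl acetate
Conditions: mCPBA, CH2Cl2, 0 °C → rt, dark
Reagents that add atoms: 3-chloroperoxybenzoic acid (mCPBA), OOC(=O)c1cccc(Cl)c1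
Why: Baeyer–Villiger oxidation: in the peracid adduct the electron-rich 2,4-dimethoxy-6-alkylphenyl group should migrate far faster than methyl, and the two ortho substituents twist the carbonyl out of conjugation so that it accepts the peracid like an aliphatic ketone.

Step 9
Reactants: 17 2-heneicosyl-4,6-dimethoxyphenyl acetate
Product: 18 6-heneicosyl-2,4-dimethoxyphenol
Conditions: K2CO3 (cat.), MeOH/THF, rt, Ar; then dil. HCl
Reagents that add atoms: none
Why: Base-catalysed transesterification of the aryl acetate with methanol releases the phenol, and exclusion of air protects the electron-rich phenoxide from oxidation.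

**Compound list**
1 | methyl acetoacetate | CC(=O)CC(=O)OC | starting material
2 | trimethyl orthoformate | COC(OC)OC | starting material
3 | methyl 3,3-dimethoxybutanoate | COC(C)(OC)CC(=O)OC | intermediate
4 | methyl (E)-3-methoxybut-2-enoate | CO/C(C)=C/C(=O)OC | intermediate
5 | lithium 1,3-dimethoxybuta-1,3-dien-1-olate (lithium dienolate) | [Li+].[O-]C(OC)=CC(OC)=C | intermediate
6 | 1,3-dimethoxy-1-(trimethylsilyloxy)buta-1,3-diene (ketene acetal geometry not defined) | C=C(OC)C=C(OC)O[Si](C)(C)C | intermediate
7 | 1-docosanol | CCCCCCCCCCCCCCCCCCCCCCO | starting material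
8 | docosanal | CCCCCCCCCCCCCCCCCCCCCC=O | intermediate
9 | tricos-1-yne | CCCCCCCCCCCCCCCCCCCCCC#C | intermediate
10 | N-methoxy-N-methylacetamide | CON(C)C(C)=O | starting material
11 | lithium tricos-1-yn-1-ide | [Li+].[C-]#CCCCCCCCCCCCCCCCCCCCCC | intermediate
12 | lithium 2-[methoxy(methyl)amino]pentacos-3-yn-2-olate (racemic; lithium hemiaminal alkoxide) | [Li+].CC([O-])(N(C)OC)C#CCCCCCCCCCCCCCCCCCCCCC | intermediate
13 | pentacos-3-yn-2-one | CC(=O)C#CCCCCCCCCCCCCCCCCCCCCC | intermediate
14 | 1-[2-heneicosyl-4,6-dimethoxy-6-(trimethylsilyloxy)cyclohexa-1,4-dien-1-yl]ethan-1-one (racemic cycloadduct) | CCCCCCCCCCCCCCCCCCCCCC1=C(C(C)=O)C(OC)(O[Si](C)(C)C)C=C(OC)C1 | intermediate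
15 | 1-(2-heneicosyl-6-hydroxy-4-methoxyphenyl)ethan-1-one | CCCCCCCCCCCCCCCCCCCCCc1cc(OC)cc(O)c1C(C)=O | intermediate
16 | 1-(2-heneicosyl-4,6-dimethoxyphenyl)ethan-1-one | CCCCCCCCCCCCCCCCCCCCCc1cc(OC)cc(OC)c1C(C)=O | intermediate
17 | 2-heneicosyl-4,6-dimethoxyphenyl acetate | CCCCCCCCCCCCCCCCCCCCCc1cc(OC)cc(OC)c1OC(C)=O | intermediate
18 | 6-heneicosyl-2,4-dimethoxyphenol | CCCCCCCCCCCCCCCCCCCCCc1cc(OC)cc(OC)c1O | target

**Step count**
Total steps: 9. Longest linear sequence: 7 (steps 3 to 9, from 1-docosanol); the diene arm (steps 1 and 2) joins at step 6.

**Steps most likely to fail**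

1. Step 6. The β-carbon of the ynone carries the long chain, so the cycloaddition may be slow. At the temperature it needs, the silyl ketene acetal diene may be used up by hydrolysis, silyl transfer or oligomerisation, or may add in an open-chain conjugate manner without ring closure. The fallback builds the arene without a cycloaddition; it sets out from docosanal 8 and returns at ketone 16. Wittig olefination of 8 with 1-(triphenylphosphoranylidene)propan-2-one (PhMe, 90 °C) should give (E)-pentacos-3-en-2-one F1. Michael addition of dimethyl malonate and Claisen ring closure (NaOMe, MeOH/THF, reflux) should give methyl 6-heneicosyl-2,4-dioxocyclohexane-1-carboxylate F2. Saponification and decarboxylation (aqueous NaOH, then HCl, heat) should lead to 5-heneicosylcyclohexane-1,3-dione F3. Oxidative aromatisation with iodine in refluxing methanol, completed if needed with Me2SO4 and K2CO3 in acetone, should give 1-heneicosyl-3,5-dimethoxybenzene F4. Friedel–Crafts acetylation (acetyl chloride, SnCl4, CH2Cl2, −10 °C) is expected at the ring position flanked by the chain and one methoxy group and para to the other, which is less hindered than the position between the two methoxy groups; this delivers 16.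

2. Step 8. Addition of the peracid to the hindered, di-ortho-substituted carbonyl may be slow enough that electrophilic oxidation of the activated ring positions competes. The fallback replaces the ketone by an aldehyde, whose oxidation with aryl migration is much easier; it sets out from alkyne 9 and returns at target 18. Lithium acetylide 11, made from 9 as in step 5, is formylated with DMF (THF, −40 °C → rt, inverse quench into cold 1 M HCl) to give tetracos-2-ynal F5. Cycloaddition with diene 6 under the conditions of step 6 should give, by way of the cycloadduct 2-heneicosyl-4,6-dimethoxy-6-(trimethylsilyloxy)cyclohexa-1,4-diene-1-carbaldehyde F6 and acidic work-up, 2-heneicosyl-6-hydroxy-4-methoxybenzaldehyde F7. Methylation (MeI, K2CO3, acetone, reflux) should give 2-heneicosyl-4,6-dimethoxybenzaldehyde F8. Dakin-type oxidation of this electron-rich aldehyde with mCPBA (CH2Cl2, 0 °C) should give 2-heneicosyl-4,6-dimethoxyphenyl formate F9, and methanolysis (K2CO3 cat., MeOH/THF, Ar) gives 18.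

3. Step 4. The enolisable, poorly soluble C22 aldehyde may undergo aldol self-condensation in the basic methanolic medium faster than it is olefinated by the diazophosphonate anion. The fallback is a Corey–Fuchs sequence without methanolic base; it sets out from docosanal 8 and returns at lithium acetylide 11. Treatment of 8 with CBr4 and PPh3 (CH2Cl2, 0 °C) should give 1,1-dibromotricos-1-ene F10. Two equivalents of n-BuLi (THF, −78 → 0 °C) should convert it by bromine–lithium exchange, elimination and 1,2-shift directly into 11, which is acylated with 10 in the same flask as in step 5.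

**Further compounds**
F1 | step 6 | (E)-pentacos-3-en-2-one | CCCCCCCCCCCCCCCCCCCCC/C=C/C(C)=O
F2 | step 6 | methyl 6-heneicosyl-2,4-dioxocyclohexane-1-carboxylate (racemic, relative configuration and enol forms not defined) | CCCCCCCCCCCCCCCCCCCCCC1CC(=O)CC(=O)C1C(=O)OC
F3 | step 6 | 5-heneicosylcyclohexane-1,3-dione | CCCCCCCCCCCCCCCCCCCCCC1CC(=O)CC(=O)C1
F4 | step 6 | 1-heneicosyl-3,5-dimethoxybenzene | CCCCCCCCCCCCCCCCCCCCCc1cc(OC)cc(OC)c1
F5 | step 8 | tetracos-2-ynal | CCCCCCCCCCCCCCCCCCCCCC#CC=O
F6 | step 8 | 2-heneicosyl-4,6-dimethoxy-6-(trimethylsilyloxy)cyclohexa-1,4-diene-1-carbaldehyde (racemic) | CCCCCCCCCCCCCCCCCCCCCC1=C(C=O)C(OC)(O[Si](C)(C)C)C=C(OC)C1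
F7 | step 8 | 2-heneicosyl-6-hydroxy-4-methoxybenzaldehyde | CCCCCCCCCCCCCCCCCCCCCc1cc(OC)cc(O)c1C=O
F8 | step 8 | 2-heneicosyl-4,6-dimethoxybenzaldehyde | CCCCCCCCCCCCCCCCCCCCCc1cc(OC)cc(OC)c1C=O
F9 | step 8 | 2-heneicosyl-4,6-dimethoxyphenyl formate | CCCCCCCCCCCCCCCCCCCCCc1cc(OC)cc(OC)c1OC=O
F10 | step 4 | 1,1-dibromotricos-1-ene | CCCCCCCCCCCCCCCCCCCCCC=C(Br)Br
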